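Ring A of this ent-labdane has no functional group on C1–C3 and lies between the quaternary carbons C10 and C4, so it is closed by stitching a traceless two-carbon unit (C1–C2) between C10 and C3. The precursor is a 2-methylcyclohexanone (ring B, ketone at C9) whose C5 carries the preformed quaternary C4 with its methyl, silyloxymethyl and formyl (C3) groups. With vinyltriphenylphosphonium bromide, Michael addition of the C10 enolate forms C1–C10 and the resulting ylide olefinates the aldehyde to form C2–C3. Both C10 epimers converge on the trans ring fusion. The C9 ketone later carries the side chain and sets C8 and C9.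

Key step: step 6

Remark: locants C1–C20 are labdane locants of the target (C18 = oxygenated carbon on C4, C19 = methyl on C4, C20 = methyl on C10, C17 = methyl on C8, C11–C16 = side chain).
Assumption: the Claisen rearrangement of step 4 passes through the chair-like transition state usual for allyl vinyl ethers, so that the (Z)-enol ether geometry fixes C4 as drawn.

Step 1
Reactants: 1 2-methylcyclohex-2-en-1-one
Product: 2 (R)-2-methylcyclohex-2-en-1-ol
Conditions: (S)-2-methyl-CBS-oxazaborolidine (10 mol %), BH3·SMe2, THF, −20 °C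
Reagents that add atoms: none
Why: Corey–Bakshi–Shibata reduction, in which the catalyst binds the ketone with the alkenyl arm as the large group and delivers hydride to one face, should give the (R)-alcohol that later relays its configuration to C5.

Step 2
Reactants: 3 prop-2-yn-1-ol
Product: 5 (Z)-3-iodo-2-methylprop-2-en-1-ol, via alkenylmagnesium alkoxide 4 (not isolated)
Conditions: MeMgBr (3 equiv), CuI (10 mol %), Et2O/THF, −10 → 25 °C; then I2, −10 °C; aq. NH4Cl
Reagents that add atoms: methylmagnesium bromide (C[Mg]Br); iodine (II)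
Why: Copper-catalysed anti-carbomagnesiation of the propargylic alkoxide forms a five-membered alkenylmagnesium chelate, so iodinolysis should give the (Z)-iodide with iodine cis to the CH2OH group.

Step 3
Reactants: 5 (Z)-3-iodo-2-methylprop-2-en-1-ol
Product: 6 tert-butyl{[(Z)-3-iodo-2-methylprop-2-en-1-yl]oxy}diphenylsilane
Conditions: t-BuPh2SiCl, imidazole, DMF, 25 °C
Reagents that add atoms: tert-butyl(chloro)diphenylsilane (CC(C)(C)[Si](Cl)(c1ccccc1)c1ccccc1)
Why: Standard silylation of a primary alcohol gives a robust ether that should survive the basic, reductive and oxidative steps up to step 14.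

Step 4
Reactants: 2 (R)-2-methylcyclohex-2-en-1-ol; 6 tert-butyl{[(Z)-3-iodo-2-methylprop-2-en-1-yl]oxy}diphenylsilane
Product: 8 (2S)-3-[(tert-butyldiphenylsilyl)oxy]-2-methyl-2-[(1S)-2-methylcyclohex-2-en-1-yl]propanal, via allyl vinyl ether 7 (not isolated)
Conditions: CuI (10 mol %), 3,4,7,8-tetramethyl-1,10-phenanthroline (20 mol %), Cs2CO3, o-xylene, 110 °C; then 140 °C
Reagents that add atoms: none
Why: CuI-catalysed C–O coupling retains the alkene geometry and the allyl vinyl ether then undergoes a Claisen rearrangement, in which the suprafacial [3,3] shift transfers the C9–O configuration to C5 and the chair-like transition state translates the (Z)-enol ether geometry into the quaternary centre C4.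

Step 5
Reactants: 8 (2S)-3-[(tert-butyldiphenylsilyl)oxy]-2-methyl-2-[(1S)-2-methylcyclohex-2-en-1-yl]propanal
Product: 10 (2S)-3-[(tert-butyldiphenylsilyl)oxy]-2-methyl-2-[(1S)-2-methyl-3-oxocyclohexyl]propanal (both C10 epimers), via borane adduct 9 (not isolated)
Conditions: BH3·SMe2, THF, 0 → 25 °C; then [C5H5NH][CrO3Cl], CH2Cl2, 40 °C
Reagents that add atoms: pyridinium chlorochromate ([O-][Cr](=O)(=O)Cl.c1cc[nH+]cc1)
Why: Hydroboration places boron on the less substituted alkene carbon C9 while the aldehyde is reduced to a borate, and chromate oxidation of both should give the C9 ketone and return the C3 aldehyde; the C10 configuration does not matter because step 6 erases it.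

Step 6
Reactants: 10 (2S)-3-[(tert-butyldiphenylsilyl)oxy]-2-methyl-2-[(1S)-2-methyl-3-oxocyclohexyl]propanal (both C10 epimers); 11 ethenyl(triphenyl)phosphonium bromide
Product: 14 (4aR,5S,8aR)-5-{[(tert-butyldiphenylsilyl)oxy]methyl}-5,8a-dimethyl-3,4,4a,5,8,8a-hexahydronaphthalen-1(2H)-one, via potassium enolate 12 (not isolated), via phosphorus ylide 13 (not isolated)
Conditions: KOt-Bu (1.05 equiv), THF/t-BuOH, 0 °C; then 25 → 50 °C
Reagents that add atoms: none
Why: KOt-Bu equilibrates 10 to the more substituted C9–C10 enolate 12 (both C10 epimers give the same enolate), which adds in Michael fashion to the vinylphosphonium salt to form C1–C10 and the ylide 13, and the ylide then olefinates the non-enolisable C3 aldehyde intramolecularly (Wittig) to form the C2=C3 bond. The closest known reaction type is the Michael addition–intramolecular Wittig annulation of ketone enolates with vinyltriphenylphosphonium salts. Ring A closes in the Wittig event by 6-exo-trig attack of the ylide carbon C2 on the aldehyde carbon C3. The new quaternary stereocentre C10 is controlled by the adjacent C5 stereocentre: the bulky C4 substituent sits pseudo-axial on the enolate and the acceptor enters anti to it, which places C1 trans to C4 and should give the trans ring fusion. The step needs regioselectivity for C10 over C8, which rests on enolate equilibration and on the fact that only the C10 adduct holds the ylide within reach of the aldehyde, and chemoselectivity, which rests on the aldehyde having no α-hydrogen.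

Step 7
Reactants: 14 (4aR,5S,8aR)-5-{[(tert-butyldiphenylsilyl)oxy]methyl}-5,8a-dimethyl-3,4,4a,5,8,8a-hexahydronaphthalen-1(2H)-one
Product: 15 (4aR,5S,8aR)-5-{[(tert-butyldiphenylsilyl)oxy]methyl}-5,8a-dimethyloctahydronaphthalen-1(2H)-one
Conditions: H2 (1 atm), 10% Pd/C, EtOAc, 25 °C
Reagents that add atoms: none
Why: Heterogeneous hydrogenation should saturate the disubstituted C2–C3 alkene and leave the ketone and the silyl ether untouched; no stereocentre is formed.

Step 8
Reactants: 15 (4aR,5S,8aR)-5-{[(tert-butyldiphenylsilyl)oxy]methyl}-5,8a-dimethyloctahydronaphthalen-1(2H)-one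
Product: 16 (4aR,5S,8aR)-5-{[(tert-butyldiphenylsilyl)oxy]methyl}-2,5,8a-trimethyloctahydronaphthalen-1(2H)-one (both C8 epimers)
Conditions: LiN(i-Pr)2, THF, −78 °C; MeI, −78 → 0 °C
Reagents that add atoms: iodomethane (CI)
Why: C10 is quaternary, so only the C8 enolate can form and its methylation installs C17; the C8 configuration is erased in step 9.

Step 9
Reactants: 16 (4aR,5S,8aR)-5-{[(tert-butyldiphenylsilyl)oxy]methyl}-2,5,8a-trimethyloctahydronaphthalen-1(2H)-one (both C8 epimers)
Product: 17 (4aR,5S,8aR)-5-{[(tert-butyldiphenylsilyl)oxy]methyl}-2,5,8a-trimethyl-3,4,4a,5,6,7,8,8a-octahydronaphthalen-1-yl trifluoromethanesulfonate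
Conditions: KN(SiMe3)2, THF, −78 °C; PhNTf2, −78 → 0 °C
Reagents that add atoms: N-phenylbis(trifluoromethanesulfonimide) (O=S(=O)(N(c1ccccc1)S(=O)(=O)C(F)(F)F)C(F)(F)F)
Why: Removal of the remaining C8 hydrogen gives the tetrasubstituted potassium enolate, whose O-sulfonylation fixes the C8=C9 double bond as the enol triflate.

Step 10
Reactants: 18 (R)-5-methoxy-3-methyl-5-oxopentanoic acid
Product: 20 (S)-4-methyloxan-2-one, via hydroxy acid 19 (not isolated)
Conditions: NaH (1.0 equiv), THF, 0 °C; LiBH4, 25 °C; then 2 M HCl, 25 °C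
Reagents that add atoms: none
Why: As its sodium carboxylate the acid terminus is inert to LiBH4, which reduces only the ester, and acidification lactonises the hydroxy acid without touching the stereocentre (the future C13).

Step 11
Reactants: 20 (S)-4-methyloxan-2-one
Product: 21 methyl (R)-5-iodo-3-methylpentanoate
Conditions: Me3SiI, CH2Cl2, 25 °C; then MeOH, 25 °C
Reagents that add atoms: iodotrimethylsilane (C[Si](C)(C)I); methanol (CO)
Why: Me3SiI opens the lactone by SN2 attack of iodide at the alkyl–oxygen carbon and acid-promoted methanolysis of the silyl ester gives the methyl ester, with the stereocentre remote from both reacting sites.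

Step 12
Reactants: 17 (4aR,5S,8aR)-5-{[(tert-butyldiphenylsilyl)oxy]methyl}-2,5,8a-trimethyl-3,4,4a,5,6,7,8,8a-octahydronaphthalen-1-yl trifluoromethanesulfonate; 21 methyl (R)-5-iodo-3-methylpentanoate
Product: 23 methyl (3S)-5-[(4aS,5S,8aR)-5-{[(tert-butyldiphenylsilyl)oxy]methyl}-2,5,8a-trimethyl-3,4,4a,5,6,7,8,8a-octahydronaphthalen-1-yl]-3-methylpentanoate, via alkylzinc iodide 22 (not isolated)
Conditions: Zn dust, LiCl, THF, 40 °C (21 → 22); then 17, Pd(OAc)2 (5 mol %), SPhos (10 mol %), THF/NMP, 60 °C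
Reagents that add atoms: none
Why: Zinc insertion into the primary iodide tolerates the ester and Negishi coupling of the alkylzinc with the hindered enol triflate (comparable to 2,6,6-trisubstituted cyclohexenyl triflates) should form C9–C11 with the alkene position and C13 retained.

Step 13
Reactants: 23 methyl (3S)-5-[(4aS,5S,8aR)-5-{[(tert-butyldiphenylsilyl)oxy]methyl}-2,5,8a-trimethyl-3,4,4a,5,6,7,8,8a-octahydronaphthalen-1-yl]-3-methylpentanoate
Product: 25 methyl (3S)-5-[(1S,2S,4aS,5S,8aR)-5-{[(tert-butyldiphenylsilyl)oxy]methyl}-2-hydroxy-2,5,8a-trimethyldecahydronaphthalen-1-yl]-3-methylpentanoate, via alkylborane 24 (not isolated)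
Conditions: BH3·THF, THF, 0 → 25 °C; then H2O2, aq. NaHCO3, 0 → 25 °C
Reagents that add atoms: hydrogen peroxide (OO)
Why: In this hydroboration–oxidation boron adds to C8, the alkene carbon remote from quaternary C10, and boron and hydrogen add syn from the face opposite the axial C20 methyl, so oxidation with retention should give the equatorial C8 hydroxyl (axial C17) and the C9 hydrogen trans to C20 (equatorial side chain).

Step 14
Reactants: 25 methyl (3S)-5-[(1S,2S,4aS,5S,8aR)-5-{[(tert-butyldiphenylsilyl)oxy]methyl}-2-hydroxy-2,5,8a-trimethyldecahydronaphthalen-1-yl]-3-methylpentanoate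
Product: 26 methyl (3S)-5-[(1S,2S,4aS,5S,8aR)-2-hydroxy-5-(hydroxymethyl)-2,5,8a-trimethyldecahydronaphthalen-1-yl]-3-methylpentanoate
Conditions: Bu4NF, AcOH, THF, 25 → 40 °C
Reagents that add atoms: none
Why: Fluoride cleaves the silyl ether, the acetic acid buffer protects the methyl ester, and the tertiary alcohol is unaffected.

Step 15
Reactants: 26 methyl (3S)-5-[(1S,2S,4aS,5S,8aR)-2-hydroxy-5-(hydroxymethyl)-2,5,8a-trimethyldecahydronaphthalen-1-yl]-3-methylpentanoate; 27 (Z)-2-methylbut-2-enoic acid (angelic acid)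
Product: 29 methyl (3S)-5-[(1S,2S,4aS,5S,8aR)-2-hydroxy-2,5,8a-trimethyl-5-({[(Z)-2-methylbut-2-enoyl]oxy}methyl)decahydronaphthalen-1-yl]-3-methylpentanoate, via mixed anhydride 28 (not isolated)
Conditions: 2,4,6-trichlorobenzoyl chloride, Et3N, toluene, 25 °C (27 → 28); then 26, 80 °C, no 4-(dimethylamino)pyridine
Reagents that add atoms: none
Why: Yamaguchi-type mixed-anhydride acylation without a nucleophilic catalyst should acylate only the primary C18 hydroxyl (the tertiary C8 hydroxyl is inert) and avoid the addition–elimination that isomerises angelates to tiglates.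

Step 16
Reactants: 29 methyl (3S)-5-[(1S,2S,4aS,5S,8aR)-2-hydroxy-2,5,8a-trimethyl-5-({[(Z)-2-methylbut-2-enoyl]oxy}methyl)decahydronaphthalen-1-yl]-3-methylpentanoate
Product: 30 (3S)-5-[(1S,2S,4aS,5S,8aR)-2-hydroxy-2,5,8a-trimethyl-5-({[(Z)-2-methylbut-2-enoyl]oxy}methyl)decahydronaphthalen-1-yl]-3-methylpentanoic acid (CNP0315745.1)
Conditions: Me3SnOH, ClCH2CH2Cl, 70 °C; then 1 M HCl (work-up)
Reagents that add atoms: trimethyltin hydroxide (C[Sn](C)(C)O)
Why: Me3SnOH should cleave the unhindered methyl ester under neutral conditions, while the neopentyl, α-branched and conjugated angelate reacts much more slowly and keeps its (Z)-geometry.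

Compound list
1 | 2-methylcyclohex-2-en-1-one | CC1=CCCCC1=O | starting material
2 | (R)-2-methylcyclohex-2-en-1-ol | CC1=CCCC[C@H]1O | intermediate
3 | prop-2-yn-1-ol | C#CCO | starting material
4 | bromomagnesium (Z)-3-(bromomagnesio)-2-methylprop-2-en-1-olate | C/C(CO[Mg]Br)=C/[Mg]Br | intermediate
5 | (Z)-3-iodo-2-methylprop-2-en-1-ol | C/C(CO)=C/I | intermediate
6 | tert-butyl{[(Z)-3-iodo-2-methylprop-2-en-1-yl]oxy}diphenylsilane | C/C(CO[Si](c1ccccc1)(c1ccccc1)C(C)(C)C)=C/I | intermediate
7 | tert-butyl{[(Z)-2-methyl-3-{[(R)-2-methylcyclohex-2-en-1-yl]oxy}prop-2-en-1-yl]oxy}diphenylsilane | CC1=CCCC[C@H]1O/C=C(/C)CO[Si](c1ccccc1)(c1ccccc1)C(C)(C)C | intermediate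
8 | (2S)-3-[(tert-butyldiphenylsilyl)oxy]-2-methyl-2-[(1S)-2-methylcyclohex-2-en-1-yl]propanal | O=C[C@](C)(CO[Si](c1ccccc1)(c1ccccc1)C(C)(C)C)[C@H]1CCCC=C1C | intermediate
9 | borane adduct of 8 (C9–BH2 and C3–O–BH2, simplest monomeric form; syn addition anti to the C5 substituent) | BOC[C@](C)(CO[Si](c1ccccc1)(c1ccccc1)C(C)(C)C)[C@H]1CCC[C@H](B)[C@H]1C | intermediate
10 | (2S)-3-[(tert-butyldiphenylsilyl)oxy]-2-methyl-2-[(1S)-2-methyl-3-oxocyclohexyl]propanal (both C10 epimers) | O=C[C@](C)(CO[Si](c1ccccc1)(c1ccccc1)C(C)(C)C)[C@H]1CCCC(=O)C1C | intermediate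
11 | ethenyl(triphenyl)phosphonium bromide | C=C[P+](c1ccccc1)(c1ccccc1)c1ccccc1.[Br-] | starting material
12 | potassium C9–C10 enolate of 10 | O=C[C@](C)(CO[Si](c1ccccc1)(c1ccccc1)C(C)(C)C)[C@H]1CCCC([O-])=C1C.[K+] | intermediate
13 | phosphorus ylide (C10 quaternary, bearing CH2–CH=PPh3 trans to the C5 substituent) | O=C[C@](C)(CO[Si](c1ccccc1)(c1ccccc1)C(C)(C)C)[C@H]1CCCC(=O)[C@]1(C)CC=P(c1ccccc1)(c1ccccc1)c1ccccc1 | intermediate
14 | (4aR,5S,8aR)-5-{[(tert-butyldiphenylsilyl)oxy]methyl}-5,8a-dimethyl-3,4,4a,5,8,8a-hexahydronaphthalen-1(2H)-one | CC(C)(C)[Si](c1ccccc1)(c1ccccc1)OC[C@@]1(C)C=CC[C@]2(C)[C@@H]1CCCC2=O | intermediate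
15 | (4aR,5S,8aR)-5-{[(tert-butyldiphenylsilyl)oxy]methyl}-5,8a-dimethyloctahydronaphthalen-1(2H)-one | CC(C)(C)[Si](c1ccccc1)(c1ccccc1)OC[C@@]1(C)CCC[C@]2(C)[C@@H]1CCCC2=O | intermediate
16 | (4aR,5S,8aR)-5-{[(tert-butyldiphenylsilyl)oxy]methyl}-2,5,8a-trimethyloctahydronaphthalen-1(2H)-one (both C8 epimers) | CC(C)(C)[Si](c1ccccc1)(c1ccccc1)OC[C@@]1(C)CCC[C@]2(C)[C@@H]1CCC(C)C2=O | intermediate
17 | (4aR,5S,8aR)-5-{[(tert-butyldiphenylsilyl)oxy]methyl}-2,5,8a-trimethyl-3,4,4a,5,6,7,8,8a-octahydronaphthalen-1-yl trifluoromethanesulfonate | CC(C)(C)[Si](c1ccccc1)(c1ccccc1)OC[C@@]1(C)CCC[C@]2(C)[C@@H]1CCC(C)=C2OS(=O)(=O)C(F)(F)F | intermediate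
18 | (R)-5-methoxy-3-methyl-5-oxopentanoic acid | COC(=O)C[C@H](C)CC(=O)O | starting material
19 | (S)-5-hydroxy-3-methylpentanoic acid | OCC[C@H](C)CC(=O)O | intermediate
20 | (S)-4-methyloxan-2-one | O=C1C[C@@H](C)CCO1 | intermediate
21 | methyl (R)-5-iodo-3-methylpentanoate | COC(=O)C[C@@H](C)CCI | intermediate
22 | [(R)-5-methoxy-3-methyl-5-oxopentyl]zinc iodide | COC(=O)C[C@@H](C)CC[Zn]I | intermediate
23 | methyl (3S)-5-[(4aS,5S,8aR)-5-{[(tert-butyldiphenylsilyl)oxy]methyl}-2,5,8a-trimethyl-3,4,4a,5,6,7,8,8a-octahydronaphthalen-1-yl]-3-methylpentanoate | CC(C)(C)[Si](c1ccccc1)(c1ccccc1)OC[C@@]1(C)CCC[C@]2(C)[C@@H]1CCC(C)=C2CC[C@H](C)CC(=O)OC | intermediate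
24 | C8 alkylborane from 23 (simplest monomeric form) | CC(C)(C)[Si](c1ccccc1)(c1ccccc1)OC[C@@]1(C)CCC[C@]2(C)[C@@H]1CC[C@](C)(B)[C@H]2CC[C@H](C)CC(=O)OC | intermediate
25 | methyl (3S)-5-[(1S,2S,4aS,5S,8aR)-5-{[(tert-butyldiphenylsilyl)oxy]methyl}-2-hydroxy-2,5,8a-trimethyldecahydronaphthalen-1-yl]-3-methylpentanoate | CC(C)(C)[Si](c1ccccc1)(c1ccccc1)OC[C@@]1(C)CCC[C@]2(C)[C@@H]1CC[C@](C)(O)[C@H]2CC[C@H](C)CC(=O)OC | intermediate
26 | methyl (3S)-5-[(1S,2S,4aS,5S,8aR)-2-hydroxy-5-(hydroxymethyl)-2,5,8a-trimethyldecahydronaphthalen-1-yl]-3-methylpentanoate | OC[C@@]1(C)CCC[C@]2(C)[C@@H]1CC[C@](C)(O)[C@H]2CC[C@H](C)CC(=O)OC | intermediate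
27 | (Z)-2-methylbut-2-enoic acid (angelic acid) | C/C=C(/C)C(=O)O | starting material
28 | (Z)-2-methylbut-2-enoic 2,4,6-trichlorobenzoic anhydride | C/C=C(/C)C(=O)OC(=O)c1c(Cl)cc(Cl)cc1Cl | intermediate
29 | methyl (3S)-5-[(1S,2S,4aS,5S,8aR)-2-hydroxy-2,5,8a-trimethyl-5-({[(Z)-2-methylbut-2-enoyl]oxy}methyl)decahydronaphthalen-1-yl]-3-methylpentanoate | C/C=C(/C)C(=O)OC[C@@]1(C)CCC[C@]2(C)[C@@H]1CC[C@](C)(O)[C@H]2CC[C@H](C)CC(=O)OC | intermediate
30 | (3S)-5-[(1S,2S,4aS,5S,8aR)-2-hydroxy-2,5,8a-trimethyl-5-({[(Z)-2-methylbut-2-enoyl]oxy}methyl)decahydronaphthalen-1-yl]-3-methylpentanoic acid (CNP0315745.1) | C/C=C(/C)C(=O)OC[C@@]1(C)CCC[C@]2(C)[C@@H]1CC[C@](C)(O)[C@H]2CC[C@H](C)CC(=O)O | target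

Total step count: 16.
Longest linear sequence: 13 steps (from 3 through steps 2, 3, 4, 5, 6, 7, 8, 9, 12, 13, 14, 15 and 16).

Steps most likely to fail

Step 6 (key step). Michael addition through the less substituted C8 enolate, reversible aldol trapping of the aldehyde by that enolate, or retro-Michael loss of the C4 unit from the C10 enolate may outrun the annulation. The fallback sets out from 10 and returns at 14, and makes the two bonds one at a time. Methylenation of the aldehyde of 10 with Ph3P=CH2 (THF, −78 °C, the aldehyde reacting before the ketone) gives the vinyl ketone F1. Me3SiCl, NaI and Et3N in MeCN give the more substituted silyl enol ether F2. Palladium-catalysed allylation of F2 with allyl methyl carbonate (Pd2(dba)3, Ph2PCH2CH2PPh2, THF) puts the allyl group on C10 anti to the C5 substituent and gives the allyl ketone F3. Ring-closing metathesis with the second-generation Grubbs catalyst (CH2Cl2, 40 °C) then forms the C2=C3 bond with loss of ethene and returns 14.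

Step 4. The rearrangement may pass partly or wholly through a boat-like transition state, because in the chair the silyloxymethyl group must sit pseudo-axial next to the C10 methyl; this would erode or invert C4. The fallback sets out from 3 and 2 and returns at 10. It uses the (E)-enol ether, in which only the small methyl group is pseudo-axial in the chair, and exchanges the roles of the two one-carbon arms on C4. Zirconium-catalysed carboalumination of 3 (Me3Al, Cp2ZrCl2, CH2Cl2; then I2) gives (E)-3-iodo-2-methylprop-2-en-1-ol F4, which is protected as the 4-methoxybenzyl ether F5. The same CuI-catalysed coupling with 2 gives the (E)-enol ether F6, whose chair Claisen rearrangement gives the aldehyde F7; its formyl group is the future C18 and its CH2O(4-methoxybenzyl) arm the future C3. NaBH4 gives the alcohol F8, t-BuPh2SiCl and imidazole give the silyl ether F9, and DDQ (CH2Cl2/H2O) frees the C3 alcohol F10. Hydroboration of F10 with BH3·SMe2 gives the borane adduct 9 of the main route, and the chromate oxidation of step 5 returns 10.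

Step 13. Hydroboration of the hindered tetrasubstituted C8=C9 alkene may be slow, so that reduction of the methyl ester by the borane competes. The fallback sets out from 15 and returns at 25, and introduces C17 last. KN(SiMe3)2 and PhNTf2 convert 15 into the enol triflate F11, and Negishi coupling with 22 (Pd(OAc)2, SPhos) gives the trisubstituted alkene F12. Hydroboration (BH3·THF, 0 °C), fast for this alkene, gives the alkylborane F13 and oxidation (H2O2, NaHCO3) the secondary alcohol F14. Dess–Martin periodinane gives the C8 ketone F15, in which the epimerisable C9 keeps the equatorial side chain, and Ph3P=CH2 gives the exocyclic alkene F16. Oxymercuration (Hg(OAc)2, THF/H2O) gives the organomercurial F17 by equatorial attack of water on C8, and NaBH4 reduction returns 25.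

Further compounds
F1 | step 6 | vinyl ketone (aldehyde carbon of 10 converted into CH=CH2; C4 and C5 as in 10; both C10 epimers) | C=C[C@](C)(CO[Si](c1ccccc1)(c1ccccc1)C(C)(C)C)[C@H]1CCCC(=O)C1C
F2 | step 6 | trimethylsilyl enol ether of F1 at C9–C10 | C=C[C@](C)(CO[Si](c1ccccc1)(c1ccccc1)C(C)(C)C)[C@H]1CCCC(O[Si](C)(C)C)=C1C
F3 | step 6 | allyl ketone (C10 quaternary, allyl trans to the C5 substituent) | C=C[C@](C)(CO[Si](c1ccccc1)(c1ccccc1)C(C)(C)C)[C@H]1CCCC(=O)[C@]1(C)CC=C
F4 | step 4 | (E)-3-iodo-2-methylprop-2-en-1-ol | C/C(CO)=C\I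
F5 | step 4 | 1-({[(E)-3-iodo-2-methylprop-2-en-1-yl]oxy}methyl)-4-methoxybenzene | C/C(COCc1ccc(OC)cc1)=C\I
F6 | step 4 | (E)-enol ether of 2 (4-methoxybenzyl analogue of 7) | CC1=CCCC[C@H]1O/C=C(\C)COCc1ccc(OC)cc1
F7 | step 4 | aldehyde with exchanged arms (CHO = future C18, CH2O-4-methoxybenzyl = future C3) | O=C[C@@](C)(COCc1ccc(OC)cc1)[C@H]1CCCC=C1C
F8 | step 4 | primary alcohol from F7 | OC[C@@](C)(COCc1ccc(OC)cc1)[C@H]1CCCC=C1C
F9 | step 4 | tert-butyldiphenylsilyl ether of F8 | CC(C)(C)[Si](c1ccccc1)(c1ccccc1)OC[C@@](C)(COCc1ccc(OC)cc1)[C@H]1CCCC=C1C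
F10 | step 4 | C3 alcohol after removal of the 4-methoxybenzyl group | CC(C)(C)[Si](c1ccccc1)(c1ccccc1)OC[C@@](C)(CO)[C@H]1CCCC=C1C
F11 | step 13 | enol triflate of 15 (C8=C9, no C17) | CC(C)(C)[Si](c1ccccc1)(c1ccccc1)OC[C@@]1(C)CCC[C@]2(C)[C@@H]1CCC=C2OS(=O)(=O)C(F)(F)F
F12 | step 13 | trisubstituted C8=C9 alkene carrying the side chain | CC(C)(C)[Si](c1ccccc1)(c1ccccc1)OC[C@@]1(C)CCC[C@]2(C)[C@@H]1CCC=C2CC[C@H](C)CC(=O)OC
F13 | step 13 | C8 alkylborane from F12 (simplest monomeric form) | CC(C)(C)[Si](c1ccccc1)(c1ccccc1)OC[C@@]1(C)CCC[C@]2(C)[C@@H]1CC[C@H](B)[C@H]2CC[C@H](C)CC(=O)OC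
F14 | step 13 | secondary C8 alcohol (OH and H9 on the face opposite C20) | CC(C)(C)[Si](c1ccccc1)(c1ccccc1)OC[C@@]1(C)CCC[C@]2(C)[C@@H]1CC[C@H](O)[C@H]2CC[C@H](C)CC(=O)OC
F15 | step 13 | C8 ketone (side chain equatorial at C9) | CC(C)(C)[Si](c1ccccc1)(c1ccccc1)OC[C@@]1(C)CCC[C@]2(C)[C@@H]1CCC(=O)[C@H]2CC[C@H](C)CC(=O)OC
F16 | step 13 | exocyclic C8=C17 alkene | CC(C)(C)[Si](c1ccccc1)(c1ccccc1)OC[C@@]1(C)CCC[C@]2(C)[C@@H]1CCC(=C)[C@H]2CC[C@H](C)CC(=O)OC
F17 | step 13 | C17 acetoxymercurio C8 alcohol | CC(C)(C)[Si](c1ccccc1)(c1ccccc1)OC[C@@]1(C)CCC[C@]2(C)[C@@H]1CC[C@@](O)(C[Hg]OC(C)=O)[C@H]2CC[C@H](C)CC(=O)OC
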